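**Retrosynthetic overview**
1. The last bond made is C4–C4a. It closes the pyran ring: a naphthylmethyl radical, made from the benzylic C–H of an open-chain aryl ether, is captured by nickel at the neighbouring C–I. This step sets C4.
2. O1–C2 comes from a Mitsunobu etherification of 2-iodoresorcinol with an (S)-4-naphthylbutan-2-ol. Inversion gives 2R.
3. C4–C1' comes from hydroboration of (S)-but-3-en-2-ol and B-alkyl Suzuki coupling with 4,5-dimethoxynaphthalen-1-yl triflate.
4. The naphthalene comes from a Diels–Alder reaction of 3-methoxybenzyne with 2-methoxyfuran, followed by opening of the bridged ketal.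
5. Ring order: the second naphthalene ring is formed first (step 2) and the pyran ring last (step 7). Both benzene rings are bought.

Assumption: (S)-but-3-en-2-ol (≥98 % ee), 2-methoxyfuran and LDA solution are bought. The minor 2,4-cis epimer from step 7 is removed by chromatography.

**Step 1**
Reactants: 1 3-bromophenol
Product: 2 3-bromoanisole
Conditions: MeI, K2CO3, acetone, reflux
Reagents that add atoms: iodomethane, CI
Why: Williamson ether synthesis, in which the phenoxide is the only nucleophile and attacks MeI by SN2; no stereocentre is involved.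

**Step 2**
Reactants: 2 3-bromoanisole; 3 2-methoxyfuran
Product: 6 4,5-dimethoxynaphthalen-1-ol, via 3-methoxybenzyne 4 (not isolated), via oxa-bridged cycloadduct 5 (not isolated)
Conditions: LDA (1.2 equiv), 3 (3 equiv), THF, −78 °C → rt; then 1 M HCl
Reagents that add atoms: none
Why: Aryne Diels–Alder reaction, in which LDA lithiates 2 between Br and OMe, LiBr loss gives the polarised aryne 4, its more electrophilic carbon (meta to OMe) bonds to the nucleophilic C5 of 2-methoxyfuran so that the ketal carbon of 5 lies peri to the aryl OMe, and acid opening of the bridged ketal aromatises to the 4,5-dimethoxy-1-naphthol; no stereocentre survives.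

**Step 3**
Reactants: 6 4,5-dimethoxynaphthalen-1-ol
Product: 7 4,5-dimethoxynaphthalen-1-yl trifluoromethanesulfonate
Conditions: Tf2O, pyridine, CH2Cl2, 0 °C, under N2
Reagents that add atoms: triflic anhydride, O=S(=O)(OS(=O)(=O)C(F)(F)F)C(F)(F)F
Why: O-sulfonylation of the only free OH turns C1'–O into a cross-coupling handle, and the methyl ethers are inert; no stereocentre is involved.

**Step 4**
Reactants: 8 (S)-but-3-en-2-ol; 7 4,5-dimethoxynaphthalen-1-yl trifluoromethanesulfonate
Product: 10 (S)-4-(4,5-dimethoxynaphthalen-1-yl)butan-2-ol, via bis(9-BBN) adduct 9 (not isolated)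
Conditions: 8, 9-BBN-H (2.1 equiv), THF, 0 °C → rt; then 7, Pd(OAc)2/SPhos (5/10 mol %), 3 M aq. K3PO4, THF, 60 °C
Reagents that add atoms: none
Why: Anti-Markovnikov hydroboration followed by B-alkyl Suzuki–Miyaura coupling, in which 9-BBN first caps the OH, then adds to the terminal carbon, and the primary alkylborane couples with the triflate; the carbinol centre is not touched and stays S.

**Step 5**
Reactants: 11 resorcinol
Product: 12 2-iodoresorcinol
Conditions: I2, NaHCO3, H2O, 0 °C → rt
Reagents that add atoms: iodine, II
Why: Electrophilic aromatic iodination of the resorcinolate in water goes to the doubly activated C2 between the two oxygens (a known preparative selectivity), which fixes the later C4a position; no stereocentre is involved.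

**Step 6**
Reactants: 10 (S)-4-(4,5-dimethoxynaphthalen-1-yl)butan-2-ol; 12 2-iodoresorcinol
Product: 13 (R)-3-{[4-(4,5-dimethoxynaphthalen-1-yl)butan-2-yl]oxy}-2-iodophenol
Conditions: 12 (2.5 equiv), PPh3, DIAD (1.3 equiv each), THF, 0 °C → rt
Reagents that add atoms: none
Why: Mitsunobu reaction, in which the phenol displaces the oxyphosphonium group by SN2 with clean inversion (S → R), setting C2 of the target, while the excess diol suppresses double alkylation.

**Step 7**
Reactants: 13 (R)-3-{[4-(4,5-dimethoxynaphthalen-1-yl)butan-2-yl]oxy}-2-iodophenol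
Product: 15 cladonaphchrom A, (2R,4S)-4-(4,5-dimethoxynaphthalen-1-yl)-2-methylchroman-5-ol, via naphthylmethyl radical 14 (not isolated)
Conditions: NiBr2·glyme (25 mol %), dtbbpy (30 mol %), 4CzIPN (5 mol %), 2,6-lutidine (30 mol %), K2HPO4 (2 equiv), DMA, 456 nm LED, 30 °C; 13 added by syringe pump over 16 h (final 0.01 M)
Reagents that add atoms: none
Why: Proposed new method: excited 4CzIPN oxidises the electron-rich 4-alkyl-1,8-dimethoxynaphthalene unit (about +1.1 to +1.2 V vs SCE) to its radical cation, base removes the only benzylic proton to give the planar radical 14, this is trapped by the aryl–Ni(II) formed from the C–I bond of the same molecule (slow addition keeps free 13 below the nickel loading, so the radical arises on a nickel-bearing molecule), and C4–C4a reductive elimination from Ni(III) closes the ring through the half-chair with 2-Me equatorial and the naphthyl pseudo-axial, away from the peri 5-OH, which sets C4 as S (2,4-trans) under control of C2; the closest known reaction types are Ni/photoredox C(sp3)–H arylation by amine radical-cation deprotonation and Ni/photoredox benzylic C–H arylation to 1,1-diarylalkanes.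

**Compound list**
1 | 3-bromophenol | Oc1cccc(Br)c1 | starting material
2 | 3-bromoanisole | COc1cccc(Br)c1 | intermediate
3 | 2-methoxyfuran | COc1ccco1 | starting material
4 | 3-methoxybenzyne | COC1=CC=CC#C1 | intermediate
5 | 1,8-dimethoxy-1,4-dihydro-1,4-epoxynaphthalene (racemic) | COc1cccc2c1C1(OC)C=CC2O1 | intermediate
6 | 4,5-dimethoxynaphthalen-1-ol | COc1ccc(O)c2cccc(OC)c12 | intermediate
7 | 4,5-dimethoxynaphthalen-1-yl trifluoromethanesulfonate | COc1ccc(OS(=O)(=O)C(F)(F)F)c2cccc(OC)c12 | intermediate
8 | (S)-but-3-en-2-ol | C[C@H](O)C=C | starting material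
9 | (S)-O,C4-bis(9-borabicyclo[3.3.1]nonan-9-yl) derivative of butan-2-ol | C[C@H](OB1C2CCCC1CCC2)CCB1C2CCCC1CCC2 | intermediate
10 | (S)-4-(4,5-dimethoxynaphthalen-1-yl)butan-2-ol | C[C@H](O)CCc1ccc(OC)c2c(OC)cccc12 | intermediate
11 | resorcinol | Oc1cccc(O)c1 | starting material
12 | 2-iodoresorcinol | Oc1cccc(O)c1I | intermediate
13 | (R)-3-{[4-(4,5-dimethoxynaphthalen-1-yl)butan-2-yl]oxy}-2-iodophenol | C[C@@H](Oc1cccc(O)c1I)CCc1ccc(OC)c2c(OC)cccc12 | intermediate
14 | (3R)-1-(4,5-dimethoxynaphthalen-1-yl)-3-(3-hydroxy-2-iodophenoxy)butyl radical | C[C@@H](Oc1cccc(O)c1I)C[CH]c1ccc(OC)c2c(OC)cccc12 | intermediate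
15 | cladonaphchrom A, (2R,4S)-4-(4,5-dimethoxynaphthalen-1-yl)-2-methylchroman-5-ol | COc1cccc2c([C@@H]3C[C@@H](C)Oc4cccc(O)c43)ccc(OC)c12 | target

**Step count**
Total: 7 steps. The longest linear sequence is 6 steps (1 → 2 → 6 → 7 → 10 → 13 → 15).

**Steps most likely to fail**

Step 7 is the riskiest step. Radical 14 may be caught by a nickel aryl of another molecule, which would give oligomers. The C–I bond may simply be reduced. The stabilised radical cation may lose its proton too slowly, or the trans:cis ratio may be modest. The fallback makes the same radical 14 from an alkene instead of a C–H bond. It sets out from 7. (S)-But-3-yn-2-ol is hydroborated with pinacolborane (Cp2ZrHCl cat.) to (S,E)-4-(pinacolboryl)but-3-en-2-ol F1. Suzuki coupling of this with 7 gives (S,E)-4-(4,5-dimethoxynaphthalen-1-yl)but-3-en-2-ol F2. A Mitsunobu reaction with 12 gives the (R,E)-allylic aryl ether F3. Metal-hydride hydrogen-atom transfer to the styrene-type double bond (Fe(dpm)3, Ph(iPrO)SiH2) puts H on C3 and the radical on C4. That radical is closed onto the aryl iodide with (dtbbpy)NiBr2 and Mn as reductant, and the route comes back at 15.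

Step 2 is the second risk. LDA can add to the aryne, 2-methoxyfuran is sensitive, and naphthol 6 oxidises easily in air. The fallback generates the aryne by halogen–lithium exchange at −78 °C with no amide base present. It sets out from 12. Mono-methylation (MeI, K2CO3) gives 2-iodo-3-methoxyphenol F4, and triflation gives 2-iodo-3-methoxyphenyl trifluoromethanesulfonate F5. Adding n-BuLi to F5 and 3 in THF at −78 °C releases 4, which runs through 5 as before, and the route comes back at 6.

Step 6 is the third risk. The phenol is hindered by the ortho iodine, the alcohol is secondary, and some bis-ether or elimination product is possible. The fallback separates activation from displacement. It sets out from 10. MsCl/Et3N gives (S)-4-(4,5-dimethoxynaphthalen-1-yl)butan-2-yl methanesulfonate F6, with retention at carbon. This is displaced by the caesium phenoxide of excess 12 (Cs2CO3, DMF, 60 °C) by SN2 with inversion, and the route comes back at 13.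

**Further compounds**
F1 | step 7 | (S,E)-4-(4,4,5,5-tetramethyl-1,3,2-dioxaborolan-2-yl)but-3-en-2-ol | C[C@H](O)/C=C/B1OC(C)(C)C(C)(C)O1
F2 | step 7 | (S,E)-4-(4,5-dimethoxynaphthalen-1-yl)but-3-en-2-ol | C[C@H](O)/C=C/c1ccc(OC)c2c(OC)cccc12
F3 | step 7 | (R,E)-3-{[4-(4,5-dimethoxynaphthalen-1-yl)but-3-en-2-yl]oxy}-2-iodophenol | C[C@@H](Oc1cccc(O)c1I)/C=C/c1ccc(OC)c2c(OC)cccc12
F4 | step 2 | 2-iodo-3-methoxyphenol | COc1cccc(O)c1I
F5 | step 2 | 2-iodo-3-methoxyphenyl trifluoromethanesulfonate | COc1cccc(OS(=O)(=O)C(F)(F)F)c1I
F6 | step 6 | (S)-4-(4,5-dimethoxynaphthalen-1-yl)butan-2-yl methanesulfonate | C[C@H](OS(C)(=O)=O)CCc1ccc(OC)c2c(OC)cccc12
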